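## Retrosynthetic overview

1. Numbering: ring A is C1 (OMe), C2 (H), C3 (OH), C4 (ring B, the hydroquinone ring), C5 (CH2CH2–ring C), C6 (H). The strategy reads the vicinal pair C3–O / C4–ring B as the two carbons of an aryl ynol ether. The other four carbons, C2–C1(OMe)–C6–C5(chain), are the diene carbons C3–C6 of a 4-methoxy-6-alkyl-2-pyranone.
2. Key disconnection: bonds C2–C3 and C4–C5 of ring A. Both form in one operation by a silver-catalysed formal [4+2] of pyranone 4 with siloxyalkyne 10, followed by loss of CO2 from bridged lactone 11. Ring A is the only ring built; rings B and C are bought.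
3. Pyranone 4: the CH2–CH2 bond of the chain comes from alkylating the C6-methyl anion of 1 with benzylic bromide 2.
4. Siloxyalkyne 10: made from aldehyde 5 by benzylation, one-carbon homologation to alkyne 7, oxidation of its acetylide to the ynolate, and O-silylation.
5. End game: fluoride frees the C3 phenol, which stays distinct from the C1 methyl ether throughout. Hydrogenolysis then frees the other three phenols.

Key step: step 5

Assumption: the target SMILES carries no stereodescriptor, so the tri-ortho-substituted A–B biaryl axis is treated as stereochemically undefined and is made without control.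

## Route

**Step 1**
Reactants: 1 4-methoxy-6-methyl-2H-pyran-2-one; 2 3-(benzyloxy)benzyl bromide
Product: 4 6-{2-[3-(benzyloxy)phenyl]ethyl}-4-methoxy-2H-pyran-2-one, via lithium dienolate 3 (not isolated)
Conditions: LiN(iPr)2 (1.1 equiv), THF/DMPU, −78 °C; then 2, −78 to −30 °C
Reagents that add atoms: none
Why: Vinylogous (lateral) deprotonation of the C6 methyl group gives extended dienolate 3, and SN2 alkylation by the reactive benzylic bromide should occur at the exocyclic carbon because only that site restores the conjugated pyranone, a known way to 6-(2-arylethyl)-4-methoxy-2-pyranones.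

**Step 2**
Reactants: 5 2,5-dihydroxybenzaldehyde
Product: 6 2,5-bis(benzyloxy)benzaldehyde
Conditions: BnBr (2.4 equiv), K2CO3, DMF, 60 °C, N2
Reagents that add atoms: benzyl bromide, BrCc1ccccc1
Why: Williamson ether synthesis on both phenols, where warming overcomes the hydrogen bond of the 2-OH to the aldehyde and exclusion of air protects the hydroquinone until it is capped.

**Step 3**
Reactants: 6 2,5-bis(benzyloxy)benzaldehyde
Product: 7 1,4-bis(benzyloxy)-2-ethynylbenzene
Conditions: dimethyl (1-diazo-2-oxopropyl)phosphonate, K2CO3, MeOH/THF, 0 °C to rt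
Reagents that add atoms: dimethyl (1-diazo-2-oxopropyl)phosphonate, CC(=O)C(=[N+]=[N-])P(=O)(OC)OC
Why: Seyferth–Gilbert homologation in the Ohira–Bestmann variant converts a non-enolisable aryl aldehyde into the terminal alkyne under carbonate base, which leaves the benzyl ethers untouched.

**Step 4**
Reactants: 7 1,4-bis(benzyloxy)-2-ethynylbenzene
Product: 10 ({[2,5-bis(benzyloxy)phenyl]ethynyl}oxy)tri(propan-2-yl)silane, via lithium acetylide 8 (not isolated), via lithium ynolate 9 (not isolated)
Conditions: n-BuLi (1.0 equiv), THF, −78 °C; LiOOt-Bu (from t-BuOOH and LiN(SiMe3)2, THF, −78 °C), −78 to 0 °C; iPr3SiOSO2CF3, −78 to 0 °C; rapid filtration over Et3N-deactivated silica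
Reagents that add atoms: tert-butyl hydroperoxide, CC(C)(C)OO; triisopropylsilyl trifluoromethanesulfonate, CC(C)[Si](OS(=O)(=O)C(F)(F)F)(C(C)C)C(C)C
Why: Oxidation of a lithium acetylide with lithium tert-butyl peroxide, then O-silylation of the ynolate with a bulky silyl triflate, is the standard entry to triisopropylsiloxyalkynes, and it needs one equivalent of alkyllithium, so the aryl benzyl ethers are not metalated as they could be by the excess alkyllithium of an ester-to-ynolate homologation.

**Step 5**
Reactants: 4 6-{2-[3-(benzyloxy)phenyl]ethyl}-4-methoxy-2H-pyran-2-one; 10 ({[2,5-bis(benzyloxy)phenyl]ethynyl}oxy)tri(propan-2-yl)silane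
Product: 12 {2-[2,5-bis(benzyloxy)phenyl]-3-{2-[3-(benzyloxy)phenyl]ethyl}-5-methoxyphenoxy}tri(propan-2-yl)silane, via bridged lactone 11 (not isolated)
Conditions: AgN(SO2CF3)2 (10 mol %), 4 Å molecular sieves, ClCH2CH2Cl, slow addition of 10 (1.5 equiv), rt then 70 °C
Reagents that add atoms: none
Why: Proposed new method: the silver cation binds the electron-rich triple bond of 10 and polarises it toward a silver-bound ketenium ion; C3 of 4, the α-carbon of the vinylogous ester and the site at which 4-alkoxy-2-pyranones accept electrophiles, attacks the oxygen-bearing carbon (bond C2–C3 of ring A), the resulting alkenylsilver carbon, the one bonded to ring B, adds to C6 of the methoxy-stabilised cation (bond C4–C5) with release of the catalyst, and bridged lactone 11 expels CO2 in a retro-[4+2] driven by aromatisation. The closest known reaction types are the inverse-demand Diels–Alder/decarboxylation of 2-pyranones with ynamines, the silver-catalysed formal [4+2] of siloxyalkynes with 1,2-diazines and the silver-catalysed [2+2] of siloxyalkynes with enones, but a 2-pyranone has not been paired with a siloxyalkyne, and heat alone is not relied on because the 4-methoxy group makes 4 a poor acceptor diene for an electron-rich alkyne. Ring A is closed as a six-membered carbocycle by this stepwise formal [4+2] across the C3 and C6 termini of the pyranone (one intermolecular bond, then a six-membered closure to the bicyclo[2.2.2] frame), and it is the only ring formed. No stereocentre is set, since the two bridgeheads of racemic 11 become sp2 carbons when CO2 leaves and the A–B axis forms without control. The regiochemistry required (C–O carbon of the alkyne to C3, C–aryl carbon to C6) is secured by the substrates themselves, because the ynol ether is electrophilic at C–O and nucleophilic at C–aryl while the pyranone is nucleophilic at C3 and electrophilic at C6, so either order of bond formation leads to the same constitution. The step also needs six-membered over four-membered closure, which is favoured because a cyclobutene adduct is strained and can reopen to the zwitterion, whereas only 11 has the irreversible exit through loss of CO2.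

**Step 6**
Reactants: 12 {2-[2,5-bis(benzyloxy)phenyl]-3-{2-[3-(benzyloxy)phenyl]ethyl}-5-methoxyphenoxy}tri(propan-2-yl)silane
Product: 13 2',5'-bis(benzyloxy)-6-{2-[3-(benzyloxy)phenyl]ethyl}-4-methoxy[1,1'-biphenyl]-2-ol
Conditions: Bu4NF, AcOH, THF, 0 °C to rt
Reagents that add atoms: none
Why: Fluoride-induced cleavage of an aryl silyl ether is fast even next to the biaryl axis, acetic acid buffers the phenoxide, and the benzyl and methyl ethers are inert.

**Step 7**
Reactants: 13 2',5'-bis(benzyloxy)-6-{2-[3-(benzyloxy)phenyl]ethyl}-4-methoxy[1,1'-biphenyl]-2-ol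
Product: 14 6-[2-(3-hydroxyphenyl)ethyl]-4-methoxy[1,1'-biphenyl]-2,2',5'-triol (target)
Conditions: H2 (1 atm), Pd/C (10 wt %), EtOAc/MeOH, rt; work-up under argon
Reagents that add atoms: none
Why: Catalytic hydrogenolysis should cleave the three aryl benzyl ethers while the aryl methyl ether, the biaryl bond and the saturated chain are inert, and exclusion of air keeps the free hydroquinone from oxidising.

## Compound list

1 | 4-methoxy-6-methyl-2H-pyran-2-one | COC1=CC(=O)OC(C)=C1 | starting material
2 | 3-(benzyloxy)benzyl bromide | BrCc1cccc(OCc2ccccc2)c1 | starting material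
3 | lithium 4-methoxy-6-methylidene-6H-pyran-2-olate (extended dienolate of 1) | [Li+].[O-]C1=CC(OC)=CC(=C)O1 | intermediate
4 | 6-{2-[3-(benzyloxy)phenyl]ethyl}-4-methoxy-2H-pyran-2-one | COC1=CC(=O)OC(CCc2cccc(OCc3ccccc3)c2)=C1 | intermediate
5 | 2,5-dihydroxybenzaldehyde | O=Cc1cc(O)ccc1O | starting material
6 | 2,5-bis(benzyloxy)benzaldehyde | O=Cc1cc(OCc2ccccc2)ccc1OCc1ccccc1 | intermediate
7 | 1,4-bis(benzyloxy)-2-ethynylbenzene | C#Cc1cc(OCc2ccccc2)ccc1OCc1ccccc1 | intermediate
8 | lithium [2,5-bis(benzyloxy)phenyl]acetylide | [Li+].[C-]#Cc1cc(OCc2ccccc2)ccc1OCc1ccccc1 | intermediate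
9 | lithium 2-[2,5-bis(benzyloxy)phenyl]ethyn-1-olate | [Li+].[O-]C#Cc1cc(OCc2ccccc2)ccc1OCc1ccccc1 | intermediate
10 | ({[2,5-bis(benzyloxy)phenyl]ethynyl}oxy)tri(propan-2-yl)silane | CC(C)[Si](OC#Cc1cc(OCc2ccccc2)ccc1OCc1ccccc1)(C(C)C)C(C)C | intermediate
11 | 7-[2,5-bis(benzyloxy)phenyl]-1-{2-[3-(benzyloxy)phenyl]ethyl}-5-methoxy-8-[(triisopropylsilyl)oxy]-2-oxabicyclo[2.2.2]octa-5,7-dien-3-one (racemic, transient) | O=C1OC2(CCc3cccc(OCc4ccccc4)c3)C=C(OC)C1C(O[Si](C(C)C)(C(C)C)C(C)C)=C2c5cc(OCc6ccccc6)ccc5OCc7ccccc7 | intermediate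
12 | {2-[2,5-bis(benzyloxy)phenyl]-3-{2-[3-(benzyloxy)phenyl]ethyl}-5-methoxyphenoxy}tri(propan-2-yl)silane | COc1cc(O[Si](C(C)C)(C(C)C)C(C)C)c(-c2cc(OCc3ccccc3)ccc2OCc2ccccc2)c(CCc2cccc(OCc3ccccc3)c2)c1 | intermediate
13 | 2',5'-bis(benzyloxy)-6-{2-[3-(benzyloxy)phenyl]ethyl}-4-methoxy[1,1'-biphenyl]-2-ol | COc1cc(O)c(-c2cc(OCc3ccccc3)ccc2OCc2ccccc2)c(CCc2cccc(OCc3ccccc3)c2)c1 | intermediate
14 | 6-[2-(3-hydroxyphenyl)ethyl]-4-methoxy[1,1'-biphenyl]-2,2',5'-triol | COc1cc(O)c(-c2cc(O)ccc2O)c(CCc2cccc(O)c2)c1 | target

## Step count and risks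

Total step count: 7. Longest linear sequence: 6 (steps 2, 3, 4, 5, 6, 7).

**Step 5 (new method).**
- After the first C–C bond, the cationic adduct may pass its C3 proton to the alkenylsilver carbon. The sequence would then end as plain alkenylation of the pyranone instead of ring closure.
- Closure to a four-membered ring may compete.
- The ortho benzyloxy oxygen of ring B may capture the activated ynol ether carbon, with migration of its benzyl group.
- The siloxyalkyne may be used up by hydrolysis or self-addition before the weakly nucleophilic pyranone reacts.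

The fallback uses known chemistry and makes the A–B bond by cross-coupling on a ring A whose substitution is fixed by a carboxyl placeholder. It sets out from 2 and returns at 14. Commercial methyl 2-hydroxy-4-methoxy-6-methylbenzoate is benzylated (BnBr, K2CO3, DMF) to methyl 2-(benzyloxy)-4-methoxy-6-methylbenzoate F1. Lateral lithiation (LiN(iPr)2, THF, −78 °C) and alkylation with 2 gives methyl 2-(benzyloxy)-6-{2-[3-(benzyloxy)phenyl]ethyl}-4-methoxybenzoate F2. Hydrolysis of the hindered ester (KOH, DMSO/H2O, 100 °C) gives 2-(benzyloxy)-6-{2-[3-(benzyloxy)phenyl]ethyl}-4-methoxybenzoic acid F3. Decarboxylative iodination (I2, K3PO4, MeCN, 100 °C) places the halogen on the carbon that is to bear ring B, giving 1-(benzyloxy)-3-{2-[3-(benzyloxy)phenyl]ethyl}-2-iodo-5-methoxybenzene F4. In parallel, 2-bromobenzene-1,4-diol is benzylated to 1,4-bis(benzyloxy)-2-bromobenzene F5. Bromine–lithium exchange (n-BuLi, THF, −78 °C), B(OiPr)3 and acidic work-up convert it into [2,5-bis(benzyloxy)phenyl]boronic acid F6. Suzuki–Miyaura coupling of F4 with F6 (Pd(OAc)2, 2-dicyclohexylphosphino-2',6'-dimethoxybiphenyl, K3PO4, toluene/H2O, 100 °C) gives 2,2',5'-tris(benzyloxy)-6-{2-[3-(benzyloxy)phenyl]ethyl}-4-methoxy-1,1'-biphenyl F7. Hydrogenolysis under the conditions of step 7 gives 14.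

**Step 4.**
- Oxygen transfer to the less nucleophilic aryl acetylide may be incomplete.
- Silylation may occur at carbon instead of oxygen.
- The ynol ether may hydrolyse during purification.

The fallback reaches the ynolate by a 1,2-aryl shift with measured amounts of base instead of by acetylide oxidation. It sets out from 6 and returns at 9, and so at 10. Dibromomethyllithium (CH2Br2, LiN(iPr)2, THF, −90 °C) adds to 6 to give racemic 1-[2,5-bis(benzyloxy)phenyl]-2,2-dibromoethan-1-ol F8. Dess–Martin periodinane gives 1-[2,5-bis(benzyloxy)phenyl]-2,2-dibromoethan-1-one F9. One equivalent of LiN(SiMe3)2 at −78 °C gives lithium 1-[2,5-bis(benzyloxy)phenyl]-2,2-dibromoethen-1-olate F10. One equivalent of n-BuLi, followed by warming, triggers bromine–lithium exchange and the Kowalski rearrangement to 9, which is silylated as in step 4.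

**Step 1.**
- Metalation at ring carbon C3 may compete.
- Proton exchange between product and dienolate may lead to double alkylation.
- The amide base may attack the lactone carbonyl.

The fallback replaces alkylation with condensation and reduction. It sets out from 1 and returns at 4. Vinylogous aldol condensation of 1 with 3-(benzyloxy)benzaldehyde (Mg(OMe)2, MeOH, reflux) gives 6-{(E)-2-[3-(benzyloxy)phenyl]ethenyl}-4-methoxy-2H-pyran-2-one F11. Diimide (TsNHNH2, NaOAc, THF/H2O, reflux) saturates only the disubstituted exocyclic alkene and spares the benzyl ether and the ring double bonds, giving 4.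

## Further compounds

F1 | step 5 | methyl 2-(benzyloxy)-4-methoxy-6-methylbenzoate | COC(=O)c1c(C)cc(OC)cc1OCc1ccccc1
F2 | step 5 | methyl 2-(benzyloxy)-6-{2-[3-(benzyloxy)phenyl]ethyl}-4-methoxybenzoate | COC(=O)c1c(CCc2cccc(OCc3ccccc3)c2)cc(OC)cc1OCc1ccccc1
F3 | step 5 | 2-(benzyloxy)-6-{2-[3-(benzyloxy)phenyl]ethyl}-4-methoxybenzoic acid | OC(=O)c1c(CCc2cccc(OCc3ccccc3)c2)cc(OC)cc1OCc1ccccc1
F4 | step 5 | 1-(benzyloxy)-3-{2-[3-(benzyloxy)phenyl]ethyl}-2-iodo-5-methoxybenzene | COc1cc(OCc2ccccc2)c(I)c(CCc2cccc(OCc3ccccc3)c2)c1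
F5 | step 5 | 1,4-bis(benzyloxy)-2-bromobenzene | Brc1cc(OCc2ccccc2)ccc1OCc1ccccc1
F6 | step 5 | [2,5-bis(benzyloxy)phenyl]boronic acid | OB(O)c1cc(OCc2ccccc2)ccc1OCc1ccccc1
F7 | step 5 | 2,2',5'-tris(benzyloxy)-6-{2-[3-(benzyloxy)phenyl]ethyl}-4-methoxy-1,1'-biphenyl | COc1cc(OCc2ccccc2)c(-c2cc(OCc3ccccc3)ccc2OCc2ccccc2)c(CCc2cccc(OCc3ccccc3)c2)c1
F8 | step 4 | 1-[2,5-bis(benzyloxy)phenyl]-2,2-dibromoethan-1-ol (racemic) | OC(C(Br)Br)c1cc(OCc2ccccc2)ccc1OCc1ccccc1
F9 | step 4 | 1-[2,5-bis(benzyloxy)phenyl]-2,2-dibromoethan-1-one | O=C(C(Br)Br)c1cc(OCc2ccccc2)ccc1OCc1ccccc1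
F10 | step 4 | lithium 1-[2,5-bis(benzyloxy)phenyl]-2,2-dibromoethen-1-olate | [Li+].[O-]C(=C(Br)Br)c1cc(OCc2ccccc2)ccc1OCc1ccccc1
F11 | step 1 | 6-{(E)-2-[3-(benzyloxy)phenyl]ethenyl}-4-methoxy-2H-pyran-2-one | COC1=CC(=O)OC(/C=C/c2cccc(OCc3ccccc3)c2)=C1
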